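The flavone is cut at the C3–C4 bond of the pyranone (ring C). Both carbons bear oxygen (C4=O, C3–OMe) and are already linked through O1–C2, so each is traced back to an aldehyde carbon. The precursor is an aryl ether dialdehyde: a salicylaldehyde-type A ring O-alkylated by an α-aryl glycolaldehyde unit that carries the B ring. Carbene (acyl-anion) catalysis closes it; one operation forms C3–C4, closes ring C as an acyloin and, after oxidation in the same flask, gives the 3-hydroxyflavone. The dialdehyde comes from a Mitsunobu union of a tetra-oxygenated salicylaldehyde with an O-prenylated mandelate, then reduction and double oxidation.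

Key step: step 11

Remark 1: the target has no stereocentre and no stereogenic double bond, so there is no enantiomer to select; 11–16 are racemic and their stereocentres are erased in step 11.
Remark 2: phloroglucinaldehyde has one ring oxygen too few for the A ring, so its formyl carbon is converted into the C8 oxygen (steps 2–4) and the aldehyde is put back ortho to the phenol (step 6).
Remark 3: O5 and O7 are carried as SEM ethers rather than acid-labile acetals, so that the last step uses fluoride and the aryl prenyl ether is never exposed to acid.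

Step 1
Reactants: 1 2,4,6-trihydroxybenzaldehyde
Product: 2 2-hydroxy-4,6-bis{[2-(trimethylsilyl)ethoxy]methoxy}benzaldehyde
Conditions: SEMCl (2.1 equiv), i-Pr2NEt (2.5 equiv), CH2Cl2, 0 °C to rt
Reagents that add atoms: 2-(trimethylsilyl)ethoxymethyl chloride (SEMCl), C[Si](C)(C)CCOCCl
Why: O-alkylation with an α-chloro ether (Williamson type) should take the para OH and one ortho OH, while the last ortho OH is held in a hydrogen bond to the formyl oxygen and stays free, as is usual for chloromethyl ethers on this aldehyde.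

Step 2
Reactants: 2 2-hydroxy-4,6-bis{[2-(trimethylsilyl)ethoxy]methoxy}benzaldehyde
Product: 3 2-(benzyloxy)-4,6-bis{[2-(trimethylsilyl)ethoxy]methoxy}benzaldehyde
Conditions: BnBr (1.2 equiv), K2CO3, DMF, 50 °C
Reagents that add atoms: benzyl bromide, BrCc1ccccc1
Why: Williamson etherification of the chelated phenol under mild heating masks the oxygen that later becomes O1 with a group removable by hydrogenolysis.

Step 3
Reactants: 3 2-(benzyloxy)-4,6-bis{[2-(trimethylsilyl)ethoxy]methoxy}benzaldehyde
Product: 5 2-(benzyloxy)-4,6-bis{[2-(trimethylsilyl)ethoxy]methoxy}phenol, via aryl formate 4 (not isolated)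
Conditions: mCPBA (1.3 equiv), CH2Cl2, 0 °C to rt; aq. NaHCO3 wash; then K2CO3 (0.2 equiv), MeOH, rt
Reagents that add atoms: 3-chloroperoxybenzoic acid (mCPBA), OOC(=O)c1cccc(Cl)c1
Why: Baeyer–Villiger (Dakin-type) oxidation should proceed with migration of the very electron-rich trialkoxyaryl group to give formate 4, whose methanolysis unveils the phenol oxygen that is missing from the starting aldehyde.

Step 4
Reactants: 5 2-(benzyloxy)-4,6-bis{[2-(trimethylsilyl)ethoxy]methoxy}phenol
Product: 6 1-(benzyloxy)-2-methoxy-3,5-bis{[2-(trimethylsilyl)ethoxy]methoxy}benzene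
Conditions: MeI (1.5 equiv), K2CO3, DMF, rt
Reagents that add atoms: iodomethane, CI
Why: Williamson methylation of the only free phenol installs the future 8-methoxy group between the benzyloxy and SEM-oxy carbons.

Step 5
Reactants: 6 1-(benzyloxy)-2-methoxy-3,5-bis{[2-(trimethylsilyl)ethoxy]methoxy}benzene
Product: 7 2-methoxy-3,5-bis{[2-(trimethylsilyl)ethoxy]methoxy}phenol
Conditions: H2 (1 atm), 10% Pd/C, EtOAc, rt
Reagents that add atoms: none
Why: Catalytic hydrogenolysis cleaves only the benzyl ether, since SEM and methyl ethers are inert and no alkene is present at this stage.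

Step 6
Reactants: 7 2-methoxy-3,5-bis{[2-(trimethylsilyl)ethoxy]methoxy}phenol
Product: 8 2-hydroxy-3-methoxy-4,6-bis{[2-(trimethylsilyl)ethoxy]methoxy}benzaldehyde
Conditions: MgCl2 (2 equiv), Et3N (4 equiv), (CH2O)n (5 equiv), MeCN, reflux
Reagents that add atoms: paraformaldehyde (as formaldehyde), C=O
Why: Magnesium-mediated ortho-formylation (Casnati–Skattebøl) delivers formaldehyde within the magnesium phenoxide to the only free ortho carbon, not to the carbon between the two SEM ethers, and a second formaldehyde oxidises the benzylic alkoxide to the aldehyde.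

Step 7
Reactants: 9 vanillylmandelic acid (racemic 2-hydroxy-2-(4-hydroxy-3-methoxyphenyl)acetic acid); 10 prenyl bromide (1-bromo-3-methylbut-2-ene, 2.3 equiv)
Product: 11 racemic 3-methylbut-2-enyl 2-hydroxy-2-[3-methoxy-4-(3-methylbut-2-enyloxy)phenyl]acetate
Conditions: K2CO3 (2.5 equiv), DMF, rt
Reagents that add atoms: none
Why: Carbonate-mediated SN2 alkylation takes both the carboxylate and the phenoxide while the secondary alcohol is not deprotonated, and the prenyl ester is only a carrier that is reduced away in step 9.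

Step 8
Reactants: 8 2-hydroxy-3-methoxy-4,6-bis{[2-(trimethylsilyl)ethoxy]methoxy}benzaldehyde; 11 racemic 3-methylbut-2-enyl 2-hydroxy-2-[3-methoxy-4-(3-methylbut-2-enyloxy)phenyl]acetate
Product: 12 racemic 3-methylbut-2-enyl 2-(2-formyl-6-methoxy-3,5-bis{[2-(trimethylsilyl)ethoxy]methoxy}phenoxy)-2-[3-methoxy-4-(3-methylbut-2-enyloxy)phenyl]acetate
Conditions: PPh3 (1.5 equiv), DIAD (1.5 equiv), THF, 0 °C to rt
Reagents that add atoms: none
Why: Mitsunobu etherification lets the acidic salicylaldehyde-type phenol displace the activated benzylic alkoxyphosphonium ion (the new stereocentre is racemic and is erased later), and the base-free conditions avoid the aldol of the α-aryloxy ester onto the ortho aldehyde that leads to benzofurans.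

Step 9
Reactants: 12 racemic 3-methylbut-2-enyl 2-(2-formyl-6-methoxy-3,5-bis{[2-(trimethylsilyl)ethoxy]methoxy}phenoxy)-2-[3-methoxy-4-(3-methylbut-2-enyloxy)phenyl]acetate
Product: 13 racemic 2-(2-(hydroxymethyl)-6-methoxy-3,5-bis{[2-(trimethylsilyl)ethoxy]methoxy}phenoxy)-2-[3-methoxy-4-(3-methylbut-2-enyloxy)phenyl]ethan-1-ol
Conditions: LiAlH4 (2 equiv), THF, 0 °C; aqueous NaOH work-up
Reagents that add atoms: none
Why: Hydride reduction takes the ester and the aldehyde to the diol, while SEM, aryl alkyl and prenyl ethers are inert to LiAlH4.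

Step 10
Reactants: 13 racemic 2-(2-(hydroxymethyl)-6-methoxy-3,5-bis{[2-(trimethylsilyl)ethoxy]methoxy}phenoxy)-2-[3-methoxy-4-(3-methylbut-2-enyloxy)phenyl]ethan-1-ol
Product: 14 racemic 3-methoxy-2-{1-[3-methoxy-4-(3-methylbut-2-enyloxy)phenyl]-2-oxoethoxy}-4,6-bis{[2-(trimethylsilyl)ethoxy]methoxy}benzaldehyde
Conditions: Dess–Martin periodinane (3 equiv), NaHCO3 (8 equiv), CH2Cl2, 0 °C to rt; used crude at once
Reagents that add atoms: none
Why: Dess–Martin oxidation converts both primary alcohols to aldehydes under buffered, non-enolising conditions, and an excess of oxidant should outrun lactol formation of the half-oxidised material.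

Step 11
Reactants: 14 racemic 3-methoxy-2-{1-[3-methoxy-4-(3-methylbut-2-enyloxy)phenyl]-2-oxoethoxy}-4,6-bis{[2-(trimethylsilyl)ethoxy]methoxy}benzaldehyde
Product: 17 3-hydroxy-8-methoxy-2-[3-methoxy-4-(3-methylbut-2-enyloxy)phenyl]-5,7-bis{[2-(trimethylsilyl)ethoxy]methoxy}-4H-chromen-4-one, via 4-hydroxychroman-3-one acyloin 15 (not isolated), via chromane-3,4-dione 16 (not isolated)
Conditions: 2-(pentafluorophenyl)-6,7-dihydro-5H-pyrrolo[2,1-c][1,2,4]triazol-2-ium tetrafluoroborate (20 mol%), i-Pr2NEt (20 mol%), degassed THF, rt, Ar; then I2 (1.2 equiv), K2CO3 (3 equiv), t-BuOH, 0 °C to rt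
Reagents that add atoms: none
Why: Proposed new method: the triazolylidene adds to the less hindered aliphatic formyl group of 14, proton transfer gives the Breslow enaminol, and this acyl-anion equivalent attacks the ortho formyl carbon of the A ring in a 6-exo-trig closure that forms C3–C4, closes the pyranone ring as acyloin 15 and releases the carbene. The closest known reaction type is the carbene-catalysed intramolecular crossed benzoin of salicylaldehyde-derived keto aldehydes to 3-hydroxychroman-4-ones; an aldehyde–aldehyde case with an α-aryloxy aldehyde as donor is not established. Iodine and carbonate then oxidise 15 through its enediolate to dione 16, which enolises towards C2 to the aromatic 3-hydroxy-4-pyranone 17; the regioisomeric acyloin (aryl aldehyde as donor) would converge on the same product. The transient stereocentres at C2 and C4 of 15 need no control because both are erased in 17. The step needs chemoselectivity for ring closure over expulsion of the A-ring aryloxide from the Breslow intermediate and over base-induced enolisation and aldol of the α-aryloxy aldehyde to a benzofuran; the acceptor formyl group held in a six-ring-forming position by the O1 tether, an electron-poor N-C6F5 carbene and only a catalytic amount of a tertiary amine should secure it, and prompt oxidation forestalls base-induced ring opening of the acyloin.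

Step 12
Reactants: 17 3-hydroxy-8-methoxy-2-[3-methoxy-4-(3-methylbut-2-enyloxy)phenyl]-5,7-bis{[2-(trimethylsilyl)ethoxy]methoxy}-4H-chromen-4-one
Product: 18 3,8-dimethoxy-2-[3-methoxy-4-(3-methylbut-2-enyloxy)phenyl]-5,7-bis{[2-(trimethylsilyl)ethoxy]methoxy}-4H-chromen-4-one
Conditions: MeI (2 equiv), K2CO3, acetone, 40 °C
Reagents that add atoms: iodomethane, CI
Why: Williamson O-methylation of the acidic enolic 3-OH, the only free hydroxyl in the molecule, is standard for flavonols.

Step 13
Reactants: 18 3,8-dimethoxy-2-[3-methoxy-4-(3-methylbut-2-enyloxy)phenyl]-5,7-bis{[2-(trimethylsilyl)ethoxy]methoxy}-4H-chromen-4-one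
Product: 19 5,7-dihydroxy-3,8-dimethoxy-2-[3-methoxy-4-(3-methylbut-2-enyloxy)phenyl]-4H-chromen-4-one (the target)
Conditions: TBAF (1 M in THF, 6 equiv), ethylenediamine (3 equiv), THF, 60 °C; aq. NH4Cl work-up
Reagents that add atoms: none
Why: Fluoride attack at silicon triggers β-elimination of each SEM group (fluoride-induced fragmentation to ethene, formaldehyde and the stabilised flavone phenoxide) under non-acidic conditions that leave the prenyl ether untouched, while ethylenediamine traps formaldehyde before it can hydroxymethylate C6.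

Compound list
1 | 2,4,6-trihydroxybenzaldehyde | O=Cc1c(O)cc(O)cc1O | starting material
2 | 2-hydroxy-4,6-bis{[2-(trimethylsilyl)ethoxy]methoxy}benzaldehyde | O=Cc1c(O)cc(OCOCC[Si](C)(C)C)cc1OCOCC[Si](C)(C)C | intermediate
3 | 2-(benzyloxy)-4,6-bis{[2-(trimethylsilyl)ethoxy]methoxy}benzaldehyde | O=Cc1c(OCc2ccccc2)cc(OCOCC[Si](C)(C)C)cc1OCOCC[Si](C)(C)C | intermediate
4 | 2-(benzyloxy)-4,6-bis{[2-(trimethylsilyl)ethoxy]methoxy}phenyl formate | O=COc1c(OCc2ccccc2)cc(OCOCC[Si](C)(C)C)cc1OCOCC[Si](C)(C)C | intermediate (not isolated)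
5 | 2-(benzyloxy)-4,6-bis{[2-(trimethylsilyl)ethoxy]methoxy}phenol | Oc1c(OCc2ccccc2)cc(OCOCC[Si](C)(C)C)cc1OCOCC[Si](C)(C)C | intermediate
6 | 1-(benzyloxy)-2-methoxy-3,5-bis{[2-(trimethylsilyl)ethoxy]methoxy}benzene | COc1c(OCc2ccccc2)cc(OCOCC[Si](C)(C)C)cc1OCOCC[Si](C)(C)C | intermediate
7 | 2-methoxy-3,5-bis{[2-(trimethylsilyl)ethoxy]methoxy}phenol | COc1c(O)cc(OCOCC[Si](C)(C)C)cc1OCOCC[Si](C)(C)C | intermediate
8 | 2-hydroxy-3-methoxy-4,6-bis{[2-(trimethylsilyl)ethoxy]methoxy}benzaldehyde | COc1c(O)c(C=O)c(OCOCC[Si](C)(C)C)cc1OCOCC[Si](C)(C)C | intermediate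
9 | vanillylmandelic acid, racemic | COc1cc(C(O)C(=O)O)ccc1O | starting material
10 | prenyl bromide (1-bromo-3-methylbut-2-ene) | CC(C)=CCBr | starting material
11 | 3-methylbut-2-enyl 2-hydroxy-2-[3-methoxy-4-(3-methylbut-2-enyloxy)phenyl]acetate, racemic | COc1cc(C(O)C(=O)OCC=C(C)C)ccc1OCC=C(C)C | intermediate
12 | 3-methylbut-2-enyl 2-(2-formyl-6-methoxy-3,5-bis{[2-(trimethylsilyl)ethoxy]methoxy}phenoxy)-2-[3-methoxy-4-(3-methylbut-2-enyloxy)phenyl]acetate, racemic | COc1cc(C(Oc2c(C=O)c(OCOCC[Si](C)(C)C)cc(OCOCC[Si](C)(C)C)c2OC)C(=O)OCC=C(C)C)ccc1OCC=C(C)C | intermediate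
13 | 2-(2-(hydroxymethyl)-6-methoxy-3,5-bis{[2-(trimethylsilyl)ethoxy]methoxy}phenoxy)-2-[3-methoxy-4-(3-methylbut-2-enyloxy)phenyl]ethan-1-ol, racemic | COc1cc(C(CO)Oc2c(CO)c(OCOCC[Si](C)(C)C)cc(OCOCC[Si](C)(C)C)c2OC)ccc1OCC=C(C)C | intermediate
14 | 3-methoxy-2-{1-[3-methoxy-4-(3-methylbut-2-enyloxy)phenyl]-2-oxoethoxy}-4,6-bis{[2-(trimethylsilyl)ethoxy]methoxy}benzaldehyde, racemic | O=CC(Oc1c(C=O)c(OCOCC[Si](C)(C)C)cc(OCOCC[Si](C)(C)C)c1OC)c1ccc(OCC=C(C)C)c(OC)c1 | intermediate (precursor of the key step)
15 | 4-hydroxy-8-methoxy-2-[3-methoxy-4-(3-methylbut-2-enyloxy)phenyl]-5,7-bis{[2-(trimethylsilyl)ethoxy]methoxy}chroman-3-one, racemic mixture of diastereomers | COc1c(OCOCC[Si](C)(C)C)cc(OCOCC[Si](C)(C)C)c2c1OC(c1ccc(OCC=C(C)C)c(OC)c1)C(=O)C2O | intermediate (not isolated)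
16 | 8-methoxy-2-[3-methoxy-4-(3-methylbut-2-enyloxy)phenyl]-5,7-bis{[2-(trimethylsilyl)ethoxy]methoxy}chromane-3,4-dione, racemic | COc1c(OCOCC[Si](C)(C)C)cc(OCOCC[Si](C)(C)C)c2c1OC(c1ccc(OCC=C(C)C)c(OC)c1)C(=O)C2=O | intermediate (not isolated)
17 | 3-hydroxy-8-methoxy-2-[3-methoxy-4-(3-methylbut-2-enyloxy)phenyl]-5,7-bis{[2-(trimethylsilyl)ethoxy]methoxy}-4H-chromen-4-one | COc1c(OCOCC[Si](C)(C)C)cc(OCOCC[Si](C)(C)C)c2c(=O)c(O)c(-c3ccc(OCC=C(C)C)c(OC)c3)oc12 | intermediate (product of the key step)
18 | 3,8-dimethoxy-2-[3-methoxy-4-(3-methylbut-2-enyloxy)phenyl]-5,7-bis{[2-(trimethylsilyl)ethoxy]methoxy}-4H-chromen-4-one | COc1c(OCOCC[Si](C)(C)C)cc(OCOCC[Si](C)(C)C)c2c(=O)c(OC)c(-c3ccc(OCC=C(C)C)c(OC)c3)oc12 | intermediate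
19 | 5,7-dihydroxy-3,8,3'-trimethoxy-4'-prenyloxyflavone (achiral) | COc1cc(-c2oc3c(OC)c(O)cc(O)c3c(=O)c2OC)ccc1OCC=C(C)C | target

Total step count: 13. Longest linear sequence: 12 steps (steps 1–6 and 8–13, from 1 to 19).

Steps most likely to fail

1. Step 11 (carbene-catalysed closure). The Breslow intermediate may collapse by loss of the A-ring aryloxide, or the α-aryloxy aldehyde may enolise and undergo aldol onto the aryl aldehyde, so that no acyloin forms. The fallback sets out from 14 and uses a reductive instead of an umpolung C3–C4 coupling. Samarium diiodide in THF at −78 °C (intramolecular pinacol coupling of a 1,6-dialdehyde; the aryl ketyl forms first and adds in a 6-exo mode) should give racemic 8-methoxy-2-[3-methoxy-4-(3-methylbut-2-enyloxy)phenyl]-5,7-bis{[2-(trimethylsilyl)ethoxy]methoxy}chromane-3,4-diol F1. Oxidation of this diol with IBX in DMSO, which does not cleave the C–C bond, should give dione 16, which enolises, and the route is rejoined at 17.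

2. Step 8 (Mitsunobu etherification). The doubly ortho-substituted, hydrogen-bonded phenol may be too weak a nucleophile, so that the activated alcohol is consumed by the hydrazide instead. The fallback sets out from 11 and 8 and separates activation from C–O bond formation. Appel bromination of 11 (CBr4, PPh3, CH2Cl2, 0 °C) should give racemic 3-methylbut-2-enyl 2-bromo-2-[3-methoxy-4-(3-methylbut-2-enyloxy)phenyl]acetate F2, which alkylates the potassium phenoxide of 8 (K2CO3, acetone, rt; Williamson ether synthesis) and returns to the route at 12.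

3. Step 10 (double oxidation). The half-oxidised hydroxy aldehyde may close to a seven-membered lactol that is over-oxidised to a lactone, and the α-aryloxy aldehyde may enolise or hydrate during work-up. The fallback sets out from 13 and oxidises the two alcohols in a fixed order. Activated MnO2 in CH2Cl2 should oxidise only the benzylic alcohol, giving racemic 2-{2-hydroxy-1-[3-methoxy-4-(3-methylbut-2-enyloxy)phenyl]ethoxy}-3-methoxy-4,6-bis{[2-(trimethylsilyl)ethoxy]methoxy}benzaldehyde F3. Its remaining primary alcohol is then oxidised under Parikh–Doering conditions (SO3·pyridine, DMSO, i-Pr2NEt, 0 °C), and the solution of 14 is taken directly into step 11.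

Further compounds
F1 | step 11 | 8-methoxy-2-[3-methoxy-4-(3-methylbut-2-enyloxy)phenyl]-5,7-bis{[2-(trimethylsilyl)ethoxy]methoxy}chromane-3,4-diol, racemic mixture of diastereomers | COc1c(OCOCC[Si](C)(C)C)cc(OCOCC[Si](C)(C)C)c2c1OC(c1ccc(OCC=C(C)C)c(OC)c1)C(O)C2O
F2 | step 8 | 3-methylbut-2-enyl 2-bromo-2-[3-methoxy-4-(3-methylbut-2-enyloxy)phenyl]acetate, racemic | COc1cc(C(Br)C(=O)OCC=C(C)C)ccc1OCC=C(C)C
F3 | step 10 | 2-{2-hydroxy-1-[3-methoxy-4-(3-methylbut-2-enyloxy)phenyl]ethoxy}-3-methoxy-4,6-bis{[2-(trimethylsilyl)ethoxy]methoxy}benzaldehyde, racemic | OCC(Oc1c(C=O)c(OCOCC[Si](C)(C)C)cc(OCOCC[Si](C)(C)C)c1OC)c1ccc(OCC=C(C)C)c(OC)c1
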